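**Plan**

- Retrosynthesis: after the two oxygen protecting groups are removed, ring A is cut at both ring bonds of its bromine-bearing carbon. This gives a 3-aryloxy-4-pyranone and a one-carbon bromo ylide.
- Feature used: in ring A the hydroxyl carbon, the neighbouring ether-oxygen carbon and the bromine-bearing carbon para to the hydroxyl map onto C4=O, C3–OAr and the ring oxygen of a 4-pyranone. Only that ring oxygen has to be exchanged for C–Br.
- The pyranone is cut at its ring oxygen and at C2 and C6 to an aryloxyacetone and two formamide-acetal carbons. The bond from the ether oxygen to ring A is therefore made by O-alkylation of the crowded ring B phenol with chloroacetone, not by arylation.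
- The ring B phenol goes back to 2,4,5-tribromophenol: formyl in, O-methyl on, formyl converted to hydroxyl.
- Forward order: ring B is bought, the pyranone ring is built on its oxygen (step 5), ring A is formed from it (step 6), and the two oxygens are then freed (steps 7 and 8).
- Stereochemistry: there is none to set (no stereocentre, no stereogenic double bond); only regiochemistry matters, and each precursor fixes it.

Key step: step 6

Remark: 2,4,5-tribromophenol is taken as a catalogue compound, and the ylide is drawn as adding to the alpha carbon remote from the aryloxy group (addition at the other alpha carbon would converge on the same arene).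

**Route**

Step 1
Reactants: 1 2,4,5-tribromophenol
Product: 2 3,5,6-tribromo-2-hydroxybenzaldehyde
Conditions: MgCl2, Et3N, (CH2O)n, MeCN, reflux; 1 M HCl
Reagents that add atoms: paraformaldehyde (reacts as formaldehyde), C=O
Why: Magnesium-mediated ortho-formylation (Casnati–Skattebøl reaction): the ArOMgCl phenoxide delivers formaldehyde to the only free position ortho to oxygen, and a second formaldehyde oxidises the benzylic alkoxide to the aldehyde by hydride transfer, so no regioisomer can arise.

Step 2
Reactants: 2 3,5,6-tribromo-2-hydroxybenzaldehyde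
Product: 3 3,5,6-tribromo-2-methoxybenzaldehyde
Conditions: MeI, K2CO3, DMF, rt
Reagents that add atoms: iodomethane, CI
Why: Williamson O-methylation of the acidic phenol fixes, as a methyl ether stable to every later step, the ring B oxygen that is free in the target, while the formyl carbon marks where the ether oxygen will enter.

Step 3
Reactants: 3 3,5,6-tribromo-2-methoxybenzaldehyde
Product: 5 2,3,5-tribromo-6-methoxyphenol, via aryl formate 4 (not isolated)
Conditions: mCPBA, CH2Cl2, rt; aq. NaHCO3/Na2S2O3 wash; then K2CO3 (cat.), MeOH, rt
Reagents that add atoms: 3-chloroperbenzoic acid (mCPBA), O=C(OO)c1cccc(Cl)c1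
Why: Baeyer–Villiger oxidation of the aldehyde in its Dakin sense: the ortho-methoxy group and the twisted, doubly ortho-substituted formyl group should favour aryl over hydride migration in the Criegee adduct, and the labile aryl formate is cleaved by base-catalysed methanolysis.

Step 4
Reactants: 5 2,3,5-tribromo-6-methoxyphenol; 6 chloroacetone
Product: 7 1-(2,3,5-tribromo-6-methoxyphenoxy)propan-2-one
Conditions: K2CO3, KI (cat.), acetone, reflux
Reagents that add atoms: chloroacetone (6), CC(=O)CCl
Why: Williamson ether synthesis with an activated alpha-halo ketone (iodide catalysis through iodoacetone): the doubly ortho-substituted, weakly nucleophilic phenoxide is alkylated at an unhindered primary carbon, which is far easier than arylating it.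

Step 5
Reactants: 7 1-(2,3,5-tribromo-6-methoxyphenoxy)propan-2-one; 8 N,N-dimethylformamide dimethyl acetal
Product: 10 3-(2,3,5-tribromo-6-methoxyphenoxy)-4H-pyran-4-one, via bis-enaminone 9 (not isolated)
Conditions: 8 (excess), neat, 110 °C, MeOH distilled off; evaporate; 2 M HCl, THF, 60 °C
Reagents that add atoms: N,N-dimethylformamide dimethyl acetal (8), COC(OC)N(C)C; water, O
Why: Enaminone formation with an amide acetal at both alpha carbons of the ketone (the aryloxy-activated methylene first, the methyl group on forcing), then acid hydrolysis of one enamine to the enol, 6-endo-trig addition of its oxygen to the other enaminone terminus and loss of dimethylamine, the known route from ketones with two enolisable sides to 3-substituted 4-pyranones.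

Step 6
Reactants: 10 3-(2,3,5-tribromo-6-methoxyphenoxy)-4H-pyran-4-one; 11 (bromomethyl)triphenylphosphonium bromide
Product: 15 [4-bromo-2-(2,3,5-tribromo-6-methoxyphenoxy)phenoxy]tri(propan-2-yl)silane, via silyloxypyrylium triflate 12 (not isolated), via 2H-pyranylphosphonium triflate 13 (not isolated), via dienal ylide 14 (not isolated)
Conditions: 10, iPr3SiOTf (1.0 equiv), CH2Cl2, 0 °C to rt; cannulated into Ph3P=CHBr [from 11 (1.15 equiv), KN(SiMe3)2 (1.1 equiv), THF, −78 °C]; then KN(SiMe3)2 (1.0 equiv), −78 °C to rt, then 45 °C
Reagents that add atoms: (bromomethyl)triphenylphosphonium bromide (11), BrC[P+](c1ccccc1)(c1ccccc1)c1ccccc1.[Br-]; tri(propan-2-yl)silyl trifluoromethanesulfonate, CC(C)[Si](OS(=O)(=O)C(F)(F)F)(C(C)C)C(C)C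
Why: Proposed new method: O-silylation gives the 4-silyloxypyrylium ion 12; Ph3P=CHBr adds to an alpha carbon to give the 2H-pyran 13, which opens (oxa-6π electrocyclic ring opening, or conjugate-base elimination once deprotonated) while the second charge of KN(SiMe3)2 converts the phosphonium salt into the vinylogous ylide 14. The closest known reaction types are the conversion of 2,4,6-trisubstituted pyrylium salts into benzenes by alkylidenephosphoranes and the alpha-addition of carbon nucleophiles to 4-silyloxypyrylium triflates; new are the alpha-unsubstituted pyrylium ion and the bromine-bearing ylide. Ring A closes by 6-exo-trig attack of the ylide carbon on the aldehyde carbon (intramolecular Wittig olefination), and collapse of the oxaphosphetane with loss of Ph3PO gives the arene directly, so that the new bromine-bearing carbon is bonded to the ring A CH para to the ether oxygen in the addition and to the CH ortho to the ether oxygen in the closure. No stereocentre is created: the two centres of 13 and the alkene geometry of 14 vanish on aromatisation, and the cis geometry needed for closure is reachable because the delocalised ylide and the 2H-pyran interconvert. The selectivity needed is attack at an alpha carbon and not at C4 or silicon; C4 bears the oxygen donor and is screened, like silicon, by the three isopropyl groups, both alpha carbons lead to the same benzene, and the base is kept to two equivalents in total so that no amide is left to attack the ring B hydrogen between two bromines.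

Step 7
Reactants: 15 [4-bromo-2-(2,3,5-tribromo-6-methoxyphenoxy)phenoxy]tri(propan-2-yl)silane
Product: 16 4-bromo-2-(2,3,5-tribromo-6-methoxyphenoxy)phenol
Conditions: Bu4NF, AcOH, THF, 0 °C
Reagents that add atoms: none
Why: Fluoride-induced cleavage of the aryl silyl ether, driven by the Si–F bond and buffered with acetic acid so that no free phenoxide remains; methyl ether, diaryl ether and aryl bromides are inert.

Step 8
Reactants: 16 4-bromo-2-(2,3,5-tribromo-6-methoxyphenoxy)phenol
Product: 17 3,4,6-tribromo-2-(5-bromo-2-hydroxyphenoxy)phenol (target)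
Conditions: BBr3 (3 equiv), CH2Cl2, −78 °C to rt; H2O
Reagents that add atoms: none
Why: Lewis acid demethylation of the aryl methyl ether with BBr3 (bromide attack on the O-methyl of the boron-complexed ether); the diaryl ether cannot be cleaved by SN2 and the aryl bromides are untouched, so hydrolysis of the aryl borates should give the target.

**Compound list**

1 | 2,4,5-tribromophenol | Oc1cc(Br)c(Br)cc1Br | starting material
2 | 3,5,6-tribromo-2-hydroxybenzaldehyde | O=Cc1c(O)c(Br)cc(Br)c1Br | intermediate
3 | 3,5,6-tribromo-2-methoxybenzaldehyde | O=Cc1c(OC)c(Br)cc(Br)c1Br | intermediate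
4 | 2,3,5-tribromo-6-methoxyphenyl formate | O=COc1c(OC)c(Br)cc(Br)c1Br | intermediate (not isolated)
5 | 2,3,5-tribromo-6-methoxyphenol | Oc1c(OC)c(Br)cc(Br)c1Br | intermediate
6 | chloroacetone | CC(=O)CCl | starting material
7 | 1-(2,3,5-tribromo-6-methoxyphenoxy)propan-2-one | CC(=O)COc1c(OC)c(Br)cc(Br)c1Br | intermediate
8 | N,N-dimethylformamide dimethyl acetal | COC(OC)N(C)C | starting material
9 | (1Z,4E)-1,5-bis(dimethylamino)-2-(2,3,5-tribromo-6-methoxyphenoxy)penta-1,4-dien-3-one (expected geometry, lost on ring closure) | CN(C)/C=C/C(=O)/C(Oc1c(OC)c(Br)cc(Br)c1Br)=C/N(C)C | intermediate (not isolated)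
10 | 3-(2,3,5-tribromo-6-methoxyphenoxy)-4H-pyran-4-one | O=c1ccocc1Oc1c(OC)c(Br)cc(Br)c1Br | intermediate
11 | (bromomethyl)triphenylphosphonium bromide | BrC[P+](c1ccccc1)(c1ccccc1)c1ccccc1.[Br-] | starting material
12 | 3-(2,3,5-tribromo-6-methoxyphenoxy)-4-{[tri(propan-2-yl)silyl]oxy}pyrylium trifluoromethanesulfonate | CC(C)[Si](Oc1cc[o+]cc1Oc1c(OC)c(Br)cc(Br)c1Br)(C(C)C)C(C)C.[O-]S(=O)(=O)C(F)(F)F | intermediate (not isolated)
13 | {bromo[5-(2,3,5-tribromo-6-methoxyphenoxy)-4-{[tri(propan-2-yl)silyl]oxy}-2H-pyran-2-yl]methyl}triphenylphosphonium trifluoromethanesulfonate (racemic mixture of diastereomers; both centres are lost later) | CC(C)[Si](OC1=CC(C(Br)[P+](c2ccccc2)(c2ccccc2)c2ccccc2)OC=C1Oc1c(OC)c(Br)cc(Br)c1Br)(C(C)C)C(C)C.[O-]S(=O)(=O)C(F)(F)F | intermediate (not isolated)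
14 | (2Z,4Z)-6-bromo-2-(2,3,5-tribromo-6-methoxyphenoxy)-3-{[tri(propan-2-yl)silyl]oxy}-6-(triphenylphosphoranylidene)hexa-2,4-dienal | O=C/C(Oc1c(OC)c(Br)cc(Br)c1Br)=C(O[Si](C(C)C)(C(C)C)C(C)C)\C=C/C(Br)=P(c1ccccc1)(c1ccccc1)c1ccccc1 | intermediate (not isolated)
15 | [4-bromo-2-(2,3,5-tribromo-6-methoxyphenoxy)phenoxy]tri(propan-2-yl)silane | CC(C)[Si](Oc1ccc(Br)cc1Oc1c(OC)c(Br)cc(Br)c1Br)(C(C)C)C(C)C | intermediate
16 | 4-bromo-2-(2,3,5-tribromo-6-methoxyphenoxy)phenol | Oc1ccc(Br)cc1Oc1c(OC)c(Br)cc(Br)c1Br | intermediate
17 | 3,4,6-tribromo-2-(5-bromo-2-hydroxyphenoxy)phenol | Oc1ccc(Br)cc1Oc1c(O)c(Br)cc(Br)c1Br | target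

**Step count**

Total step count: 8. Longest linear sequence: 8 steps (1 to 17).

**Steps most likely to fail**

1. Step 6 (bears the label "Proposed new method:"). The ylide may be used up by attack at silicon or at C4 instead of an alpha carbon. The ring-opened dienal may also oligomerise before the stabilised ylide closes onto the aldehyde. The fallback uses known chemistry and buys ring A instead of building it. It sets out from phenol 5. Nucleophilic aromatic substitution on 4-bromo-2-fluorobenzaldehyde (Cs2CO3, N,N-dimethylacetamide, 120 °C) should give 4-bromo-2-(2,3,5-tribromo-6-methoxyphenoxy)benzaldehyde F1. Baeyer–Villiger oxidation (mCPBA, CH2Cl2) should give 4-bromo-2-(2,3,5-tribromo-6-methoxyphenoxy)phenyl formate F2. Methanolysis (K2CO3, MeOH) then comes back to the route at phenol 16, one step before the target.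

2. Step 5. The second aminomethylenation may stall at the mono-enaminone stage, or hydrolysis of the enamines may outrun ring closure. The fallback brings in the second carbon by an irreversible enolate acylation and sets out from ketone 7. One equivalent of acetal 8 (toluene, 80 °C) should give (3Z)-4-(dimethylamino)-3-(2,3,5-tribromo-6-methoxyphenoxy)but-3-en-2-one F3; if the methyl group reacted first, the regioisomer would converge. Deprotonation of the methyl ketone (LiN(SiMe3)2, THF, −78 °C) and Claisen formylation with ethyl formate should give (4Z)-5-(dimethylamino)-3-oxo-4-(2,3,5-tribromo-6-methoxyphenoxy)pent-4-enal F4, held as its enolate and not isolated. Acid (2 M HCl, THF) should close it with loss of dimethylamine, coming back to the route at pyranone 10.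

3. Step 3. Hydride migration may compete with aryl migration in the Criegee adduct of this electron-poor aldehyde, so that oxidation ends at the carboxylic acid level. The fallback puts the oxygen in through boron and sets out from phenol 1, bypassing steps 1 and 2 as well. Iodination at the only free ortho position (N-iodosuccinimide, TsOH cat., MeCN) should give 3,4,6-tribromo-2-iodophenol F5. O-Methylation (MeI, K2CO3, DMF) should give 1,2,5-tribromo-3-iodo-4-methoxybenzene F6. Selective iodine–magnesium exchange (iPrMgCl·LiCl, THF, −40 °C) should give chloro(2,3,5-tribromo-6-methoxyphenyl)magnesium F7. Trapping with B(OMe)3 should give dimethyl (2,3,5-tribromo-6-methoxyphenyl)boronate F8. Oxidation (H2O2, NaOH, 0 °C) comes back to the route at phenol 5.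

**Further compounds**

F1 | step 6 | 4-bromo-2-(2,3,5-tribromo-6-methoxyphenoxy)benzaldehyde | O=Cc1ccc(Br)cc1Oc1c(OC)c(Br)cc(Br)c1Br
F2 | step 6 | 4-bromo-2-(2,3,5-tribromo-6-methoxyphenoxy)phenyl formate | O=COc1ccc(Br)cc1Oc1c(OC)c(Br)cc(Br)c1Br
F3 | step 5 | (3Z)-4-(dimethylamino)-3-(2,3,5-tribromo-6-methoxyphenoxy)but-3-en-2-one | CC(=O)/C(Oc1c(OC)c(Br)cc(Br)c1Br)=C/N(C)C
F4 | step 5 | (4Z)-5-(dimethylamino)-3-oxo-4-(2,3,5-tribromo-6-methoxyphenoxy)pent-4-enal | O=CCC(=O)/C(Oc1c(OC)c(Br)cc(Br)c1Br)=C/N(C)C
F5 | step 3 | 3,4,6-tribromo-2-iodophenol | Oc1c(I)c(Br)c(Br)cc1Br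
F6 | step 3 | 1,2,5-tribromo-3-iodo-4-methoxybenzene | COc1c(I)c(Br)c(Br)cc1Br
F7 | step 3 | chloro(2,3,5-tribromo-6-methoxyphenyl)magnesium | COc1c([Mg]Cl)c(Br)c(Br)cc1Br
F8 | step 3 | dimethyl (2,3,5-tribromo-6-methoxyphenyl)boronate | COB(OC)c1c(OC)c(Br)cc(Br)c1Br
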